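Turn the readings into concentrations before comparing runs.

in all of them: Z 19 mM (held)
- delta: D 0.34 M; G 10 mol%; run made earlier
- beta: D 0.53 M; G 10 mol%; run made earlier
- theta: D 0.24 M; G 15 mol%; run made earlier
- flask: D 0.24 M; G 10 mol%; time 1.0 h

- delta (time / min: J / %): 4.00: 2.1; 12.0: 6.0; 20.0: 9.8; 30.0: 11.3; 40.0: 16.6; 60.0: 19.7; 80.0: 23.3
- beta (time / min: J / %): 10.0: 3.0; 20.0: 5.1; 30.0: 8.0; 40.0: 7.0; 50.0: 10.6; 60.0: 8.5; 80.0: 13.7
- theta (time / min: J / %): 15.0: 12.2; 30.0: 19.1; 40.0: 26.5; 60.0: 30.8; 80.0: 37.2

(scatter of a reading: 1 percentage point)

- at the start none of Z is in solution

- red: doubling the saturation concentration of Z, all else as stated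
- ochre: doubling the transfer coefficient of Z, all else as stated
- amber: doubling the amount of G, all else as stated

1. J at 1.0 h, in percent of the D charged
2. the change that raises the amount of J at 1.0 h, in percent of the D charged most ("none" if none brings more than 2 percentage points) (red / ochre / amber / none)
3. amount of J at 1.0 h, in percent of the D charged, after amber

What do the last readings say? At 80.0 min the percentages spread widely: delta 23.3%, beta 13.7%, theta 37.2%. As concentrations of J they stand close together: 79.2 mM, 72.6 mM, 89.3 mM.

So what do you carry over? The hourly output W, the concentration of J present after 1.0 h, read from delta as 67.0 mM. It looks like a supply set by the gas, what is usually called a mass-transfer limitation.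

And for one molecule of D in the flask? If the runs' near-constant output holds, D molecules share W, so the chance that one ends as J is W over the charge, 27.9%.

Where is that weakest? The flask holds 24.0 mM of G, less than any run. But at the last reading beta, with 53.0 mM of G, held less J than delta with 34.0 mM, though beta's D differs too. So I commit to W for the flask.

And the changes? I expect a small gain from amber and pick red, which acts on the gas supply.

The forecast gave 28% (range 24% to 32%), chose red, and put amber at 34%, reading “a largely gas-supply-limited process”.

The flask gives 27.9%. The gains are 22 percentage points for red, 12 points for ochre and 6.8 points for amber, so the best change is red and amber reaches 34.7%.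

    Z ⇌ X, rate k1*(csat - [X]) (kL = 0.00250 s⁻¹)
    D + J → Q (k = 0.00280 M⁻¹ s⁻¹)
    D ⇌ L (K = 0.430, k = 2.20 × 10⁻⁴ s⁻¹)
    D + X + G → G + J (k = 1.80 M⁻² s⁻¹)

Here X is Z in solution, Q the other product, holding two D, and L a side form of D. The flask's output is 67.0 mM, against W of 67.0 mM. Its J stands at 27.9% through two things acting together, the slow crossing of Z to X and the path from D + J to Q: with fast crossing the flask gives 54.9%, and without that path 47.4%. At W's pace the same flask left until 2.5 h would hold 69.8% of J, yet it holds 41.7%, with D down to 1.8%.

The earlier runs and the new flask were computed for an exercise; noise was put on by code.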